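The route cuts the only C=C bond of the six-membered carbocycle. Locants: C1 is the quaternary oxirane carbon bearing C7H2OBz, C2 bears OBz, C3 bears OH, C4=C5 is the alkene, C6 is the oxirane CH. C4=C5 lies between carbinol C3 and oxirane carbon C6, so ring-closing metathesis of an acyclic cis-epoxy diene forms that bond and ring C1–C6 in one operation and touches no stereocentre. The precursor carries both benzoates, a PMB ether at O3, and the C6 vinyl group and C2 chain on the same side of the oxirane. A Sharpless epoxidation (C1, C6) and a Brown alkoxyallylboration (C2, C3) set all four stereocentres beforehand.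

Key step: step 15

Remark: TBS = tert-butyldimethylsilyl, TBDPS = tert-butyldiphenylsilyl, PMB = 4-methoxybenzyl, Bz = benzoyl, Ipc = isopinocampheyl; the absolute sense of the epoxidation and of the allylboration is assigned from the usual tartrate and pinene face rules, which are assumed to hold for these substrates.

Step 1
Reactants: 1 but-2-yne-1,4-diol
Product: 2 4-(TBS-oxy)but-2-yn-1-ol
Conditions: 1 (3 equiv), TBSCl (1 equiv), imidazole, DMF, 0 °C → rt
Reagents that add atoms: tert-butyldimethylsilyl chloride, CC(C)(C)[Si](C)(C)Cl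
Why: Silyl ether formation on a symmetrical diol used in excess should stop at the mono-ether; no stereocentre is involved.

Step 2
Reactants: 2 4-(TBS-oxy)but-2-yn-1-ol
Product: 4 (Z)-4-(TBS-oxy)-3-iodobut-2-en-1-ol, via cyclic alkenylalanate 3 (not isolated)
Conditions: Na[AlH2(OCH2CH2OMe)2], THF, 0 °C → rt; EtOAc; then I2, THF, −78 → 0 °C
Reagents that add atoms: iodine, II
Why: Hydroxyl-directed trans-hydroalumination of the propargylic alcohol puts hydride on C6 and aluminium on C1 in a five-membered alanate, and iodinolysis with retention should give only the Z iodoalkene, in which the C5 carbinol is cis to the iodine that C2 will replace.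

Step 3
Reactants: 4 (Z)-4-(TBS-oxy)-3-iodobut-2-en-1-ol
Product: 5 (Z)-4-(TBS-oxy)-1-(TBDPS-oxy)-3-iodobut-2-ene
Conditions: TBDPSCl, imidazole, CH2Cl2, 0 °C → rt
Reagents that add atoms: tert-butyldiphenylsilyl chloride, CC(C)(C)[Si](Cl)(c1ccccc1)c1ccccc1
Why: Silyl ether formation at the only free hydroxyl masks O5, so the ester of step 4 cannot lactonise onto it and only one allylic alcohol is free in step 6.

Step 4
Reactants: 5 (Z)-4-(TBS-oxy)-1-(TBDPS-oxy)-3-iodobut-2-ene
Product: 6 methyl (Z)-2-[(TBS-oxy)methyl]-4-(TBDPS-oxy)but-2-enoate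
Conditions: Pd(OAc)2 (5 mol %), PPh3 (10 mol %), CO (1 atm), MeOH, Et3N, DMF, 60 °C
Reagents that add atoms: carbon monoxide, [C-]#[O+]; methanol, CO
Why: Palladium-catalysed alkoxycarbonylation (oxidative addition of zerovalent palladium into the C–I bond, CO insertion, methanolysis) replaces iodine by the C2 carbon with retention of the alkene geometry.

Step 5
Reactants: 6 methyl (Z)-2-[(TBS-oxy)methyl]-4-(TBDPS-oxy)but-2-enoate
Product: 7 (E)-2-[(TBS-oxy)methyl]-4-(TBDPS-oxy)but-2-en-1-ol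
Conditions: i-Bu2AlH (2.5 equiv), CH2Cl2, −78 → 0 °C
Reagents that add atoms: none
Why: 1,2-Reduction of the enoate by an aluminium hydride at low temperature gives the allylic alcohol and leaves the silyl ethers and the alkene geometry alone.

Step 6
Reactants: 7 (E)-2-[(TBS-oxy)methyl]-4-(TBDPS-oxy)but-2-en-1-ol
Product: 8 [(2S,3S)-2-[(TBS-oxy)methyl]-3-[(TBDPS-oxy)methyl]oxiran-2-yl]methanol
Conditions: Ti(OiPr)4 (30 mol %), D-(−)-diisopropyl tartrate (36 mol %), t-BuOOH (2 equiv), 4 Å molecular sieves, CH2Cl2, −20 °C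
Reagents that add atoms: tert-butyl hydroperoxide, CC(C)(C)OO
Why: Katsuki–Sharpless asymmetric epoxidation: the titanium tartrate complex binds the C2 hydroxyl and transfers oxygen suprafacially to one face of C1=C6, so the tartrate chirality sets C1 and C6 together (the D-(−) ester should give the (2S,3S)-oxirane by the empirical face rule) and C2 and C5 stay cis.

Step 7
Reactants: 8 [(2S,3S)-2-[(TBS-oxy)methyl]-3-[(TBDPS-oxy)methyl]oxiran-2-yl]methanol
Product: 9 (2S,3S)-2-[(TBS-oxy)methyl]-3-[(TBDPS-oxy)methyl]oxirane-2-carbaldehyde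
Conditions: Dess–Martin periodinane, NaHCO3, CH2Cl2, 0 °C → rt
Reagents that add atoms: none
Why: Buffered Dess–Martin oxidation converts the primary alcohol into the aldehyde, whose α-carbon is quaternary and cannot epimerise.

Step 8
Reactants: 10 4-methoxybenzyl alcohol; 11 allyl bromide
Product: 13 allyl 4-methoxybenzyl ether, via sodium 4-methoxybenzyl oxide 12 (not isolated)
Conditions: NaH, THF, 0 °C; then 11, n-Bu4NI (cat.), 0 °C → rt
Reagents that add atoms: none
Why: Williamson ether synthesis of a primary alkoxide with an allylic bromide.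

Step 9
Reactants: 9 (2S,3S)-2-[(TBS-oxy)methyl]-3-[(TBDPS-oxy)methyl]oxirane-2-carbaldehyde; 13 allyl 4-methoxybenzyl ether
Product: 18 (1S,2R)-1-[(2R,3S)-2-[(TBS-oxy)methyl]-3-[(TBDPS-oxy)methyl]oxiran-2-yl]-2-(PMB-oxy)but-3-en-1-ol, via (Z)-alkoxyallyllithium 14 (not isolated), via lithium allyl(methoxy)borate 15 (not isolated), via (Z)-alkoxyallylborane 16 (not isolated), via borinate ester 17 (not isolated)
Conditions: 13, s-BuLi, THF, −78 °C; (−)-Ipc2BOMe [from (+)-α-pinene], −78 °C; BF3·OEt2; then 9, −78 °C; then NaOH, H2O2, 0 °C → rt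
Reagents that add atoms: none
Why: Brown (Z)-γ-alkoxyallylboration through a chair transition state: the isopinocampheyl groups from (+)-α-pinene choose the aldehyde face (reagent control, giving 2S at C2), and the Z geometry of the borane, fixed by oxygen-chelated lithiation, becomes the syn C2/C3 pair (3R at C3).

Step 10
Reactants: 18 (1S,2R)-1-[(2R,3S)-2-[(TBS-oxy)methyl]-3-[(TBDPS-oxy)methyl]oxiran-2-yl]-2-(PMB-oxy)but-3-en-1-ol
Product: 19 (1S,2R)-1-[(2R,3S)-2-(hydroxymethyl)-3-[(TBDPS-oxy)methyl]oxiran-2-yl]-2-(PMB-oxy)but-3-en-1-ol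
Conditions: HF·pyridine, pyridine, THF, 0 °C → rt
Reagents that add atoms: none
Why: Fluoride-mediated silyl ether cleavage should distinguish kinetically between the primary TBS ether and the bulkier, more robust TBDPS ether, and the buffered non-basic medium spares the oxirane.

Step 11
Reactants: 19 (1S,2R)-1-[(2R,3S)-2-(hydroxymethyl)-3-[(TBDPS-oxy)methyl]oxiran-2-yl]-2-(PMB-oxy)but-3-en-1-ol
Product: 20 [(2S,3S)-2-[(1S,2R)-1-(benzoyloxy)-2-(PMB-oxy)but-3-en-1-yl]-3-[(TBDPS-oxy)methyl]oxiran-2-yl]methyl benzoate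
Conditions: BzCl (3 equiv), pyridine, DMAP (cat.), CH2Cl2, 0 °C → rt
Reagents that add atoms: benzoyl chloride, O=C(Cl)c1ccccc1
Why: DMAP-catalysed acylation converts both free hydroxyls (O2 and O7) into the benzoates of the target.

Step 12
Reactants: 20 [(2S,3S)-2-[(1S,2R)-1-(benzoyloxy)-2-(PMB-oxy)but-3-en-1-yl]-3-[(TBDPS-oxy)methyl]oxiran-2-yl]methyl benzoate
Product: 21 [(2S,3S)-2-[(1S,2R)-1-(benzoyloxy)-2-(PMB-oxy)but-3-en-1-yl]-3-(hydroxymethyl)oxiran-2-yl]methyl benzoate
Conditions: n-Bu4NF, AcOH (1:1), THF, 0 °C → rt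
Reagents that add atoms: none
Why: Acetic acid-buffered fluoride cleaves the remaining silyl ether and should cause neither benzoate migration nor Payne rearrangement.

Step 13
Reactants: 21 [(2S,3S)-2-[(1S,2R)-1-(benzoyloxy)-2-(PMB-oxy)but-3-en-1-yl]-3-(hydroxymethyl)oxiran-2-yl]methyl benzoate
Product: 22 [(2R,3R)-2-[(1S,2R)-1-(benzoyloxy)-2-(PMB-oxy)but-3-en-1-yl]-3-formyloxiran-2-yl]methyl benzoate
Conditions: Dess–Martin periodinane, NaHCO3, CH2Cl2, 0 °C → rt
Reagents that add atoms: none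
Why: Dess–Martin oxidation of the epoxy alcohol to the epoxy aldehyde tolerates benzoates, PMB ether and the terminal alkene, and the oxirane C–H is not acidic enough to epimerise (the descriptors change only through priorities).

Step 14
Reactants: 22 [(2R,3R)-2-[(1S,2R)-1-(benzoyloxy)-2-(PMB-oxy)but-3-en-1-yl]-3-formyloxiran-2-yl]methyl benzoate
Product: 23 [(2S,3S)-2-[(1S,2R)-1-(benzoyloxy)-2-(PMB-oxy)but-3-en-1-yl]-3-vinyloxiran-2-yl]methyl benzoate
Conditions: Ph3PCH3Br, KN(SiMe3)2, THF, 0 °C; then 22, −78 → 0 °C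
Reagents that add atoms: methyltriphenylphosphonium bromide, [Br-].C[P+](c1ccccc1)(c1ccccc1)c1ccccc1
Why: Wittig methylenation at low temperature, where the non-stabilised ylide reacts with the aldehyde much faster than with the benzoates.

Step 15
Reactants: 23 [(2S,3S)-2-[(1S,2R)-1-(benzoyloxy)-2-(PMB-oxy)but-3-en-1-yl]-3-vinyloxiran-2-yl]methyl benzoate
Product: 24 [(1S,2S,3R,6S)-2-(benzoyloxy)-3-(PMB-oxy)-7-oxabicyclo[4.1.0]hept-4-en-1-yl]methyl benzoate
Conditions: second-generation Grubbs catalyst RuCl2(=CHPh)(PCy3)(H2IMes) (5 mol %), CH2Cl2 (0.005 M), 40 °C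
Reagents that add atoms: none
Why: The ruthenium benzylidene exchanges with one terminal vinyl group (probably the less encumbered C3 vinyl) to give a ruthenium alkylidene, which adds to the other vinyl group in a [2+2] step; cycloreversion of the ruthenacyclobutane forms C4=C5 and releases ethylene, whose loss drives the reaction. The closest known reaction type is ring-closing olefin metathesis of 1,7-dienes to cyclohexenes, including dienes that carry a vinyl oxirane, allylic ethers and esters. The six-membered carbocycle C1–C6 closes by joining C4 to C5, and the ring size enforces the cis geometry of the new alkene. No stereocentre is formed, so C1, C2, C3 and C6 pass through unchanged. The step needs chemoselectivity for cyclisation over cross-metathesis, oxirane opening and olefin migration: the cis placement of the C6 vinyl group and the C2 chain on the oxirane holds the two alkenes close, high dilution suppresses oligomers, and the neutral catalyst should leave oxirane, benzoates and PMB ether alone.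

Step 16
Reactants: 24 [(1S,2S,3R,6S)-2-(benzoyloxy)-3-(PMB-oxy)-7-oxabicyclo[4.1.0]hept-4-en-1-yl]methyl benzoate
Product: 25 [(1S,2S,3R,6S)-2-(benzoyloxy)-3-hydroxy-7-oxabicyclo[4.1.0]hept-4-en-1-yl]methyl benzoate
Conditions: DDQ, CH2Cl2/aq. NaH2PO4–Na2HPO4 buffer (pH 7), 0 °C → rt
Reagents that add atoms: none
Why: Oxidative PMB ether cleavage by DDQ (hydride abstraction, then hydrolysis of the oxocarbenium ion) under neutral conditions frees O3 and should cause neither benzoate migration nor oxirane opening.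

Compound list
1 | but-2-yne-1,4-diol | OCC#CCO | starting material
2 | 4-(TBS-oxy)but-2-yn-1-ol | OCC#CCO[Si](C)(C)C(C)(C)C | intermediate
3 | cyclic sodium alkenylalanate (Al on C1, O5 bound to Al) | [Na+].COCCO[Al-]1(OCCOC)OCC=C1CO[Si](C)(C)C(C)(C)C | intermediate
4 | (Z)-4-(TBS-oxy)-3-iodobut-2-en-1-ol | OC/C=C(\I)CO[Si](C)(C)C(C)(C)C | intermediate
5 | (Z)-4-(TBS-oxy)-1-(TBDPS-oxy)-3-iodobut-2-ene | CC(C)(C)[Si](c1ccccc1)(c1ccccc1)OC/C=C(\I)CO[Si](C)(C)C(C)(C)C | intermediate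
6 | methyl (Z)-2-[(TBS-oxy)methyl]-4-(TBDPS-oxy)but-2-enoate | CC(C)(C)[Si](c1ccccc1)(c1ccccc1)OC/C=C(\C(=O)OC)CO[Si](C)(C)C(C)(C)C | intermediate
7 | (E)-2-[(TBS-oxy)methyl]-4-(TBDPS-oxy)but-2-en-1-ol | CC(C)(C)[Si](c1ccccc1)(c1ccccc1)OC/C=C(\CO)CO[Si](C)(C)C(C)(C)C | intermediate
8 | [(2S,3S)-2-[(TBS-oxy)methyl]-3-[(TBDPS-oxy)methyl]oxiran-2-yl]methanol | CC(C)(C)[Si](C)(C)OC[C@@]1(O[C@H]1CO[Si](c1ccccc1)(c1ccccc1)C(C)(C)C)CO | intermediate
9 | (2S,3S)-2-[(TBS-oxy)methyl]-3-[(TBDPS-oxy)methyl]oxirane-2-carbaldehyde | CC(C)(C)[Si](C)(C)OC[C@@]1(O[C@H]1CO[Si](c1ccccc1)(c1ccccc1)C(C)(C)C)C=O | intermediate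
10 | 4-methoxybenzyl alcohol | COc1ccc(CO)cc1 | starting material
11 | allyl bromide | C=CCBr | starting material
12 | sodium 4-methoxybenzyl oxide | [Na+].[O-]Cc1ccc(OC)cc1 | intermediate
13 | allyl 4-methoxybenzyl ether | C=CCOCc1ccc(OC)cc1 | intermediate
14 | (Z)-3-(PMB-oxy)allyllithium | [Li]C/C=C\OCc1ccc(OC)cc1 | intermediate
15 | lithium [(Z)-3-(PMB-oxy)allyl](methoxy)bis(isopinocampheyl)borate, Ipc from (+)-α-pinene | [Li+].CO[B-](C/C=C\OCc1ccc(OC)cc1)([C@@H]2C[C@@H]3C[C@H]([C@H]2C)C3(C)C)[C@@H]2C[C@@H]3C[C@H]([C@H]2C)C3(C)C | intermediate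
16 | [(Z)-3-(PMB-oxy)allyl]bis(isopinocampheyl)borane, Ipc from (+)-α-pinene | COc1ccc(CO/C=C\CB([C@@H]2C[C@@H]3C[C@H]([C@H]2C)C3(C)C)[C@@H]2C[C@@H]3C[C@H]([C@H]2C)C3(C)C)cc1 | intermediate
17 | O2-bis(isopinocampheyl)boryl derivative (borinate ester) of 18 | CC(C)(C)[Si](C)(C)OC[C@@]1(O[C@H]1CO[Si](c1ccccc1)(c1ccccc1)C(C)(C)C)[C@@H](OB([C@@H]2C[C@@H]3C[C@H]([C@H]2C)C3(C)C)[C@@H]2C[C@@H]3C[C@H]([C@H]2C)C3(C)C)[C@H](OCc1ccc(OC)cc1)C=C | intermediate
18 | (1S,2R)-1-[(2R,3S)-2-[(TBS-oxy)methyl]-3-[(TBDPS-oxy)methyl]oxiran-2-yl]-2-(PMB-oxy)but-3-en-1-ol | CC(C)(C)[Si](C)(C)OC[C@@]1(O[C@H]1CO[Si](c1ccccc1)(c1ccccc1)C(C)(C)C)[C@@H](O)[C@H](OCc1ccc(OC)cc1)C=C | intermediate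
19 | (1S,2R)-1-[(2R,3S)-2-(hydroxymethyl)-3-[(TBDPS-oxy)methyl]oxiran-2-yl]-2-(PMB-oxy)but-3-en-1-ol | OC[C@@]1(O[C@H]1CO[Si](c1ccccc1)(c1ccccc1)C(C)(C)C)[C@@H](O)[C@H](OCc1ccc(OC)cc1)C=C | intermediate
20 | [(2S,3S)-2-[(1S,2R)-1-(benzoyloxy)-2-(PMB-oxy)but-3-en-1-yl]-3-[(TBDPS-oxy)methyl]oxiran-2-yl]methyl benzoate | O=C(OC[C@@]1(O[C@H]1CO[Si](c1ccccc1)(c1ccccc1)C(C)(C)C)[C@@H](OC(=O)c1ccccc1)[C@H](OCc1ccc(OC)cc1)C=C)c1ccccc1 | intermediate
21 | [(2S,3S)-2-[(1S,2R)-1-(benzoyloxy)-2-(PMB-oxy)but-3-en-1-yl]-3-(hydroxymethyl)oxiran-2-yl]methyl benzoate | O=C(OC[C@@]1(O[C@H]1CO)[C@@H](OC(=O)c1ccccc1)[C@H](OCc1ccc(OC)cc1)C=C)c1ccccc1 | intermediate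
22 | [(2R,3R)-2-[(1S,2R)-1-(benzoyloxy)-2-(PMB-oxy)but-3-en-1-yl]-3-formyloxiran-2-yl]methyl benzoate | O=C(OC[C@@]1(O[C@H]1C=O)[C@@H](OC(=O)c1ccccc1)[C@H](OCc1ccc(OC)cc1)C=C)c1ccccc1 | intermediate
23 | [(2S,3S)-2-[(1S,2R)-1-(benzoyloxy)-2-(PMB-oxy)but-3-en-1-yl]-3-vinyloxiran-2-yl]methyl benzoate (epoxy diene) | O=C(OC[C@@]1(O[C@H]1C=C)[C@@H](OC(=O)c1ccccc1)[C@H](OCc1ccc(OC)cc1)C=C)c1ccccc1 | intermediate
24 | [(1S,2S,3R,6S)-2-(benzoyloxy)-3-(PMB-oxy)-7-oxabicyclo[4.1.0]hept-4-en-1-yl]methyl benzoate | O=C(OC[C@]12O[C@H]1C=C[C@@H](OCc1ccc(OC)cc1)[C@@H]2OC(=O)c1ccccc1)c1ccccc1 | intermediate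
25 | [(1S,2S,3R,6S)-2-(benzoyloxy)-3-hydroxy-7-oxabicyclo[4.1.0]hept-4-en-1-yl]methyl benzoate | O=C(OC[C@]12O[C@H]1C=C[C@@H](O)[C@@H]2OC(=O)c1ccccc1)c1ccccc1 | target

Total step count: 16. Longest linear sequence: 15 steps (steps 1–7 and 9–16; step 8 makes the allyl ether on a side branch).

Steps most likely to fail

Step 15 (ring-closing metathesis). The catalyst may decompose or move a double bond (allyl ether to enol ether) before the ring closes, or the diene may oligomerise by cross-metathesis. Fallback: starting from 23, cleave the PMB ether first with DDQ in buffered CH2Cl2 to give the free C3 alcohol F7. Then cyclise this allylic alcohol with the second-generation Hoveyda–Grubbs catalyst RuCl2(=CH-2-(i-PrO)C6H4)(H2IMes) in dilute CH2Cl2; a free allylic hydroxyl speeds up metathesis at the neighbouring vinyl group and the bulky ether is gone. This arrives directly at 25.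

Step 9 (allylboration of the epoxy aldehyde). Metalation of the allyl ether may be incomplete, a mismatched reagent–substrate pairing may erode facial selectivity, or the Lewis acid may open the oxirane. Fallback: starting from 7, oxidise with MnO2 in CH2Cl2 to the (Z)-enal F5, used at once, and add borane 16 to this achiral aldehyde under the conditions of step 9 to give the dienol F6, with C2 and C3 set by the reagent alone. Then epoxidise the trisubstituted C1=C6 bond with mCPBA/NaHCO3 in CH2Cl2 at 0 °C. Hydrogen bonding to the C2 hydroxyl, in the conformer that keeps the C2–H in the alkene plane next to C5 (least allylic 1,3-strain), should deliver oxygen to the required face, and the sequence rejoins the route at 18.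

Step 6 (Sharpless epoxidation). Oxygen transfer may be slow and enantiofacial selectivity eroded because C5 is cis to the directing carbinol. Fallback: switch the directing hydroxyl to O7, to which C5 is trans. Starting from 7, protect O2 with 4-methoxybenzyl trichloroacetimidate and catalytic camphorsulfonic acid to give the PMB ether F1, then cleave the TBS ether with camphorsulfonic acid in MeOH at 0 °C to the allylic alcohol F2. Epoxidise with Ti(OiPr)4, L-(+)-diisopropyl tartrate and t-BuOOH to the epoxy alcohol F3, re-silylate with TBSCl and imidazole to the silyl ether F4, and remove the PMB group with DDQ, which returns to 8.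

Further compounds
F1 | step 6 | (E)-1-(TBDPS-oxy)-4-(PMB-oxy)-3-[(TBS-oxy)methyl]but-2-ene (O2 PMB ether of 7) | CC(C)(C)[Si](c1ccccc1)(c1ccccc1)OC/C=C(\COCc1ccc(OC)cc1)CO[Si](C)(C)C(C)(C)C
F2 | step 6 | (Z)-4-(TBDPS-oxy)-2-[(PMB-oxy)methyl]but-2-en-1-ol | CC(C)(C)[Si](c1ccccc1)(c1ccccc1)OC/C=C(\COCc1ccc(OC)cc1)CO
F3 | step 6 | [(2R,3S)-3-[(TBDPS-oxy)methyl]-2-[(PMB-oxy)methyl]oxiran-2-yl]methanol | OC[C@@]1(O[C@H]1CO[Si](c1ccccc1)(c1ccccc1)C(C)(C)C)COCc1ccc(OC)cc1
F4 | step 6 | (2S,3S)-2-[(TBS-oxy)methyl]-3-[(TBDPS-oxy)methyl]-2-[(PMB-oxy)methyl]oxirane | CC(C)(C)[Si](C)(C)OC[C@@]1(O[C@H]1CO[Si](c1ccccc1)(c1ccccc1)C(C)(C)C)COCc1ccc(OC)cc1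
F5 | step 9 | (Z)-2-[(TBS-oxy)methyl]-4-(TBDPS-oxy)but-2-enal | CC(C)(C)[Si](c1ccccc1)(c1ccccc1)OC/C=C(\C=O)CO[Si](C)(C)C(C)(C)C
F6 | step 9 | (3R,4R,5Z)-7-(TBDPS-oxy)-5-[(TBS-oxy)methyl]-3-(PMB-oxy)hepta-1,5-dien-4-ol | CC(C)(C)[Si](c1ccccc1)(c1ccccc1)OC/C=C(\[C@@H](O)[C@H](OCc1ccc(OC)cc1)C=C)CO[Si](C)(C)C(C)(C)C
F7 | step 15 | [(2S,3S)-2-[(1S,2R)-1-(benzoyloxy)-2-hydroxybut-3-en-1-yl]-3-vinyloxiran-2-yl]methyl benzoate | O=C(OC[C@@]1(O[C@H]1C=C)[C@@H](OC(=O)c1ccccc1)[C@H](O)C=C)c1ccccc1
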